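**Plan**

1. Retrosynthetic cuts, in order: the O7''–sulfur bond and every benzyl-type O–C bond; then C2–C3 of flavanone ring C (O1, C2, C3, C4, C4a, C8a); then the diazo group on C3, the C4–C4a bond, and the two-carbon chain on flavone C8'' back to an allyl group on luteolin O7'' (flavone atoms double-primed, its catechol ring triple-primed).
2. Enabling feature: C2 is a para-oxygenated benzylic carbon on phenolic O1, which sits on ring A ortho to the C4 ketone, and C3 lies between that ketone and C8''. C2 can therefore start as the O–CH2 of a 4-(benzyloxy)benzyl (BOB) ether and C3 as the diazo carbon of an α-aryl-α-diazo ketone.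
3. Forward: the flavone rings are bought as luteolin. An O7''→C8'' Claisen shift and alkene cleavage give a C8'' acetaldehyde, which is joined to a metalated phloroglucinol tris-BOB ether (ring A). Oxidation and diazo transfer follow, and ring C closes last.
4. Stereochemistry: C2 comes from the chiral dirhodium carboxylate, which chooses between two enantiotopic benzylic hydrogens; C3 comes from equilibration to the 2,3-trans ketone.
5. End game: O7'' is freed from silicon and sulfated, then all benzyl-type groups are removed by hydrogenolysis.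

Key step: step 11

Assumption 1: the target is drawn as the free hydrogen sulfate; it is carried as its sodium salt and protonated only in the last operation.
Assumption 2: Rh2(S-PTTL)4 is assumed to favour the 2R series; if the sense of induction is opposite, Rh2(R-PTTL)4 is used under the same conditions.
Abbreviations: BOB = 4-(benzyloxy)benzyl; TIPS = triisopropylsilyl; Rh2(S-PTTL)4 = dirhodium tetrakis[N-phthaloyl-(S)-tert-leucinate].

**Route**

Step 1
Reactants: 1 luteolin
Product: 2 3',4'-O-(diphenylmethylene)luteolin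
Conditions: Ph2CCl2 (1.5 equiv), Ph2O, 175 °C, 0.5–1 h
Reagents that add atoms: dichlorodiphenylmethane, ClC(Cl)(c1ccccc1)c1ccccc1
Why: Catechol ketalisation with a gem-dichloride, in which only the vicinal 3',4'-hydroxyls can close the five-membered 1,3-benzodioxole; this is a standard catechol protection of luteolin- and quercetin-type flavones and is later removed by hydrogenolysis.

Step 2
Reactants: 2 3',4'-O-(diphenylmethylene)luteolin
Product: 4 7-O-allyl-5-O-benzyl-3',4'-O-(diphenylmethylene)luteolin, via 7-O-allyl ether 3 (not isolated)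
Conditions: allyl bromide (1.0 equiv), K2CO3, DMF, rt; then BnBr (2 equiv), Bu4NI (cat.), 70 °C
Reagents that add atoms: allyl bromide, C=CCBr; benzyl bromide, BrCc1ccccc1
Why: Williamson etherification in two stages: the acidic, non-chelated 7-OH is alkylated at room temperature by one equivalent of allyl bromide, whereas the 5-OH, hydrogen-bonded to the C4 carbonyl, reacts only with excess benzyl bromide on heating, so the order of addition fixes which group goes where.

Step 3
Reactants: 4 7-O-allyl-5-O-benzyl-3',4'-O-(diphenylmethylene)luteolin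
Product: 5 8-allyl-5-O-benzyl-3',4'-O-(diphenylmethylene)luteolin (7-OH free)
Conditions: PhNEt2, 200 °C, sealed tube
Reagents that add atoms: none
Why: Aromatic Claisen rearrangement ([3,3]-sigmatropic shift, then tautomerisation) of the 7-O-allyl ether should go to C8, because the C7–C8 bond of a benzopyran-4-one has the higher double-bond character (as with 7-allyloxy-chromones and -coumarins) and C6 is flanked by the benzyloxy group; the shift also frees the 7-OH and so marks it out from all other phenols.

Step 4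
Reactants: 5 8-allyl-5-O-benzyl-3',4'-O-(diphenylmethylene)luteolin
Product: 6 8-allyl-5-O-benzyl-3',4'-O-(diphenylmethylene)-7-O-(triisopropylsilyl)luteolin
Conditions: iPr3SiCl, imidazole, DMF, rt
Reagents that add atoms: triisopropylsilyl chloride, CC(C)[Si](Cl)(C(C)C)C(C)C
Why: Silylation of the only free phenol with a chlorosilane and imidazole; the triisopropylsilyl group offers the later carbenoid no C–H bond α to oxygen and resists the bases of steps 8 and 10 better than smaller silyl groups.

Step 5
Reactants: 6 8-allyl-5-O-benzyl-3',4'-O-(diphenylmethylene)-7-O-(triisopropylsilyl)luteolin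
Product: 7 flavone-8-acetaldehyde (5-OBn; 7-OTIPS; 3',4'-O-diphenylmethylene)
Conditions: OsO4 (2 mol %), NaIO4 (4 equiv), 2,6-lutidine, dioxane/H2O 3:1, rt
Reagents that add atoms: osmium tetroxide, O=[Os](=O)(=O)=O (oxygen carrier); sodium periodate, [Na+].[O-]I(=O)(=O)=O (terminal oxidant, source of the carbonyl oxygen)
Why: Lemieux–Johnson oxidation: OsO4 dihydroxylates the terminal alkene much faster than the electron-poor, conjugated C2=C3 bond of the flavone, and periodate cleaves the diol to the arylacetaldehyde, with 2,6-lutidine suppressing over-oxidation.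

Step 6
Reactants: 8 phloroglucinol; 9 4-(benzyloxy)benzyl chloride
Product: 10 1,3,5-tris[4-(benzyloxy)benzyloxy]benzene
Conditions: 9 (3.3 equiv in all), K2CO3 (4 equiv), Bu4NI (cat.), DMF, 50 °C
Reagents that add atoms: two further equivalents of 4-(benzyloxy)benzyl chloride 9, ClCc1ccc(OCc2ccccc2)cc1.ClCc1ccc(OCc2ccccc2)cc1
Why: Threefold Williamson etherification in which each of the three phenoxide oxygens of phloroglucinol displaces chloride from one molecule of 9, so that three molecules of the benzylic chloride are built into 10; carbonate in a dipolar aprotic solvent favours O- over C-alkylation, as in the known tribenzylation of phloroglucinol.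

Step 7
Reactants: 10 1,3,5-tris[4-(benzyloxy)benzyloxy]benzene
Product: 11 2-bromo-1,3,5-tris[4-(benzyloxy)benzyloxy]benzene
Conditions: NBS (1.0 equiv), CH2Cl2, –78 → –20 °C, dark
Reagents that add atoms: N-bromosuccinimide, O=C1CCC(=O)N1Br
Why: Electrophilic aromatic bromination with NBS: the 1,3,5-trialkoxybenzene core is far more nucleophilic than the mono-alkoxy rings of the BOB groups and its three free positions are equivalent, so one equivalent at low temperature should give the monobromide.

Step 8
Reactants: 11 2-bromo-1,3,5-tris[4-(benzyloxy)benzyloxy]benzene; 7 flavone-8-acetaldehyde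
Product: 14 racemic carbinol 1-[2,4,6-tris(BOB-oxy)phenyl]-2-(protected flavon-8''-yl)ethanol, via aryllithium 12 (not isolated), via arylcerium dichloride 13 (not isolated)
Conditions: n-BuLi (1.05 equiv), THF, –78 °C; anhydrous CeCl3, THF, –78 °C; then 7, –78 °C; aq. NH4Cl
Reagents that add atoms: n-butyllithium, [Li]CCCC (gives the lithium of 12); cerium trichloride, Cl[Ce](Cl)Cl (gives the cerium and chlorine of 13)
Why: Bromine–lithium exchange, transmetalation to the organocerium reagent (trivalent cerium) and 1,2-addition to the aldehyde: the weakly basic, oxophilic cerium reagent should add to the enolisable arylacetaldehyde rather than deprotonate it, and the aldehyde is far more electrophilic than the vinylogous-ester carbonyl of the flavone; the new carbinol centre forms as a racemate and is destroyed in step 9.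

Step 9
Reactants: 14 racemic carbinol
Product: 15 deoxybenzoin 1-[2,4,6-tris(BOB-oxy)phenyl]-2-(protected flavon-8''-yl)ethanone
Conditions: Dess–Martin periodinane, pyridine, CH2Cl2, 0 °C → rt
Reagents that add atoms: none
Why: Dess–Martin oxidation of the secondary benzylic alcohol to the ketone under pyridine buffering, which spares the silyl ether, the ketal and the acid-labile alkoxybenzyl ethers and avoids ionisation of the electron-rich carbinol.

Step 10
Reactants: 15 deoxybenzoin
Product: 16 α-diazo deoxybenzoin 2-diazo-1-[2,4,6-tris(BOB-oxy)phenyl]-2-(protected flavon-8''-yl)ethanone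
Conditions: p-ABSA (1.5 equiv), DBU (2 equiv), MeCN/CH2Cl2, 0 °C → rt
Reagents that add atoms: 4-acetamidobenzenesulfonyl azide, CC(=O)Nc1ccc(cc1)S(=O)(=O)N=[N+]=[N-]
Why: Regitz diazo transfer: DBU deprotonates the methylene flanked by the ketone and the flavone ring, the enolate attacks the terminal nitrogen of the sulfonyl azide, and loss of the sulfonamide leaves the α-aryl-α-diazo ketone, as known for deoxybenzoins.

Step 11
Reactants: 16 α-diazo deoxybenzoin
Product: 18 (2R,3S)-trans flavanone (O5/O7 BOB ethers; 4'-OBn; O7'' TIPS; O5'' Bn; catechol diphenylmethylene ketal), via (2R,3R)-cis flavanone 17 (not isolated)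
Conditions: Rh2(S-PTTL)4 (2 mol %), 4 Å MS, toluene, –20 °C → rt, slow addition of 16; then Et3N (0.2 equiv), CH2Cl2, rt
Reagents that add atoms: none
Why: Rh2(S-PTTL)4 (divalent rhodium) expels N2 from 16 to give a donor–acceptor rhodium carbenoid at the future C3, which takes a hydride-like benzylic hydrogen from an ortho O–CH2Ar group in a three-centre, asynchronous transition state, forming C2–C3 and leaving the hydrogen on C3. The closest known reaction type is the dirhodium-carboxylate-catalysed intramolecular C–H insertion of 2-alkoxyaryl α-diazo ketones into the ether α-C–H bond, which gives chroman-4-ones and has enantioselective variants with chiral carboxylates. Ring C closes as a six-membered ring by 1,6-C–H insertion, the carbenoid carbon and the ether carbon being linked through C4, C4a, C8a and O1. C2 is set by the catalyst, whose phthalimide-lined pocket distinguishes the two enantiotopic hydrogens of the reacting CH2 (the two ortho ethers are identical, so it does not matter which one reacts); C3 is set by thermodynamic control, the amine equilibrating any cis epimer 17 through the enol to the 2,3-trans, diequatorial ketone 18 without touching C2. The step needs C–H insertion to win over attack of the ether oxygen on the carbenoid (five-membered oxonium ylide, then 1,2-benzyl shift), over Wolff rearrangement and over any reaction on the flavone side; the para-benzyloxy group makes the benzylic C–H bond hydridic, the aryl donor tempers the carbenoid, O7'' carries a silyl group with no C–H bond α to oxygen, and every other ether CH2 is out of reach.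

Step 12
Reactants: 18 (2R,3S)-trans flavanone
Product: 19 (2R,3S)-flavanone with free 7''-OH
Conditions: Bu4NF (1.2 equiv), AcOH (1.5 equiv), THF, 0 °C
Reagents that add atoms: none
Why: Fluoride-induced cleavage of the aryl silyl ether (the phenoxide, conjugated to the flavone carbonyl, is a good leaving group); acetic acid keeps the medium from becoming basic enough to enolise C3 and open ring C by retro-oxa-Michael reaction, so C2 keeps its configuration and C3 stays trans.

Step 13
Reactants: 19 (2R,3S)-flavanone with free 7''-OH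
Product: 20 sodium 7''-O-sulfate of the protected biflavonoid
Conditions: SO3·pyridine (5 equiv), pyridine/DMF, 40 °C; then aq. NaHCO3
Reagents that add atoms: sulfur trioxide–pyridine complex, [O-]S(=O)(=O)[n+]1ccccc1; sodium hydrogencarbonate, [Na+].OC([O-])=O (gives the sodium of 20)
Why: O-Sulfation of a phenol with the sulfur trioxide–pyridine complex; 19 has a single free hydroxyl, so the sulfate can only enter at O7'', and the hydrogencarbonate work-up gives the sodium salt, which keeps the acid-labile alkoxybenzyl ethers and the C2–O1 bond away from a strong acid.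

Step 14
Reactants: 20 sodium 7''-O-sulfate of the protected biflavonoid
Product: 22 CNP0314990.1 (2R,3S), via deprotected sodium sulfate 21 (not isolated)
Conditions: H2 (1 atm), 10% Pd/C, THF/MeOH, rt; filter; then aq. HCl (1.0 equiv), 0 °C, C18 desalting, freeze-drying
Reagents that add atoms: none
Why: Catalytic hydrogenolysis of benzylic C–O bonds should remove the two benzyl ethers, both BOB groups (through the 4-hydroxybenzyl ethers to 4-methylphenol) and the diphenylmethylene ketal, while aryl sulfate salts, the flavone C2''=C3'' bond and the flavanone C2–O1 bond are known to survive these mild conditions; one equivalent of cold acid then gives the hydrogen sulfate without touching C2 or C3.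

**Compound list**

1 | luteolin | O=c1cc(-c2ccc(O)c(O)c2)oc2cc(O)cc(O)c12 | starting material
2 | 3',4'-O-(diphenylmethylene)luteolin | O=c1cc(-c2ccc3OC(c4ccccc4)(c4ccccc4)Oc3c2)oc2cc(O)cc(O)c12 | intermediate
3 | 7-O-allyl-3',4'-O-(diphenylmethylene)luteolin (not isolated) | O=c1cc(-c2ccc3OC(c4ccccc4)(c4ccccc4)Oc3c2)oc2cc(OCC=C)cc(O)c12 | intermediate
4 | 7-O-allyl-5-O-benzyl-3',4'-O-(diphenylmethylene)luteolin | O=c1cc(-c2ccc3OC(c4ccccc4)(c4ccccc4)Oc3c2)oc2cc(OCC=C)cc(OCc3ccccc3)c12 | intermediate
5 | 8-allyl-5-O-benzyl-3',4'-O-(diphenylmethylene)luteolin | O=c1cc(-c2ccc3OC(c4ccccc4)(c4ccccc4)Oc3c2)oc2c(CC=C)c(O)cc(OCc3ccccc3)c12 | intermediate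
6 | 8-allyl-5-O-benzyl-3',4'-O-(diphenylmethylene)-7-O-(triisopropylsilyl)luteolin | O=c1cc(-c2ccc3OC(c4ccccc4)(c4ccccc4)Oc3c2)oc2c(CC=C)c(O[Si](C(C)C)(C(C)C)C(C)C)cc(OCc3ccccc3)c12 | intermediate
7 | [5-benzyloxy-2-(2,2-diphenyl-1,3-benzodioxol-5-yl)-4-oxo-7-(triisopropylsilyloxy)chromen-8-yl]acetaldehyde | O=CCc1c(O[Si](C(C)C)(C(C)C)C(C)C)cc(OCc2ccccc2)c2c(=O)cc(-c3ccc4OC(c5ccccc5)(c5ccccc5)Oc4c3)oc12 | intermediate
8 | phloroglucinol | Oc1cc(O)cc(O)c1 | starting material
9 | 4-(benzyloxy)benzyl chloride | ClCc1ccc(OCc2ccccc2)cc1 | starting material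
10 | 1,3,5-tris[4-(benzyloxy)benzyloxy]benzene | c1(OCc2ccc(OCc3ccccc3)cc2)cc(OCc2ccc(OCc3ccccc3)cc2)cc(OCc2ccc(OCc3ccccc3)cc2)c1 | intermediate
11 | 2-bromo-1,3,5-tris[4-(benzyloxy)benzyloxy]benzene | Brc1c(OCc2ccc(OCc3ccccc3)cc2)cc(OCc2ccc(OCc3ccccc3)cc2)cc1OCc1ccc(OCc2ccccc2)cc1 | intermediate
12 | 2,4,6-tris[4-(benzyloxy)benzyloxy]phenyllithium (not isolated) | [Li]c1c(OCc2ccc(OCc3ccccc3)cc2)cc(OCc2ccc(OCc3ccccc3)cc2)cc1OCc1ccc(OCc2ccccc2)cc1 | intermediate
13 | dichloro{2,4,6-tris[4-(benzyloxy)benzyloxy]phenyl}cerium (not isolated) | Cl[Ce](Cl)c1c(OCc2ccc(OCc3ccccc3)cc2)cc(OCc2ccc(OCc3ccccc3)cc2)cc1OCc1ccc(OCc2ccccc2)cc1 | intermediate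
14 | racemic 1-{2,4,6-tris[4-(benzyloxy)benzyloxy]phenyl}-2-[flavon-8''-yl]ethanol, flavone unit protected as in 7 | OC(Cc1c(O[Si](C(C)C)(C(C)C)C(C)C)cc(OCc2ccccc2)c2c(=O)cc(-c3ccc4OC(c5ccccc5)(c5ccccc5)Oc4c3)oc12)c1c(OCc2ccc(OCc3ccccc3)cc2)cc(OCc2ccc(OCc3ccccc3)cc2)cc1OCc1ccc(OCc2ccccc2)cc1 | intermediate
15 | 1-{2,4,6-tris[4-(benzyloxy)benzyloxy]phenyl}-2-[flavon-8''-yl]ethanone (deoxybenzoin), flavone unit protected as in 7 | O=C(Cc1c(O[Si](C(C)C)(C(C)C)C(C)C)cc(OCc2ccccc2)c2c(=O)cc(-c3ccc4OC(c5ccccc5)(c5ccccc5)Oc4c3)oc12)c1c(OCc2ccc(OCc3ccccc3)cc2)cc(OCc2ccc(OCc3ccccc3)cc2)cc1OCc1ccc(OCc2ccccc2)cc1 | intermediate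
16 | 2-diazo-1-{2,4,6-tris[4-(benzyloxy)benzyloxy]phenyl}-2-[flavon-8''-yl]ethanone (key-step precursor) | [N-]=[N+]=C(C(=O)c1c(OCc2ccc(OCc3ccccc3)cc2)cc(OCc2ccc(OCc3ccccc3)cc2)cc1OCc1ccc(OCc2ccccc2)cc1)c1c(O[Si](C(C)C)(C(C)C)C(C)C)cc(OCc2ccccc2)c2c(=O)cc(-c3ccc4OC(c5ccccc5)(c5ccccc5)Oc4c3)oc12 | intermediate
17 | (2R,3R)-cis flavanone, C3 epimer of 18 (not isolated) | O=C1c2c(OCc3ccc(OCc4ccccc4)cc3)cc(OCc3ccc(OCc4ccccc4)cc3)cc2O[C@@H](c2ccc(OCc3ccccc3)cc2)[C@H]1c1c(O[Si](C(C)C)(C(C)C)C(C)C)cc(OCc2ccccc2)c2c(=O)cc(-c3ccc4OC(c5ccccc5)(c5ccccc5)Oc4c3)oc12 | intermediate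
18 | (2R,3S)-trans-2-[4-(benzyloxy)phenyl]-5,7-bis[4-(benzyloxy)benzyloxy]-3-[flavon-8''-yl]chroman-4-one, flavone unit with 5''-OBn, 7''-OTIPS and 3''',4'''-O-diphenylmethylene (key-step product) | O=C1c2c(OCc3ccc(OCc4ccccc4)cc3)cc(OCc3ccc(OCc4ccccc4)cc3)cc2O[C@@H](c2ccc(OCc3ccccc3)cc2)[C@@H]1c1c(O[Si](C(C)C)(C(C)C)C(C)C)cc(OCc2ccccc2)c2c(=O)cc(-c3ccc4OC(c5ccccc5)(c5ccccc5)Oc4c3)oc12 | intermediate
19 | (2R,3S)-flavanone as 18 but with free 7''-OH | O=C1c2c(OCc3ccc(OCc4ccccc4)cc3)cc(OCc3ccc(OCc4ccccc4)cc3)cc2O[C@@H](c2ccc(OCc3ccccc3)cc2)[C@@H]1c1c(O)cc(OCc2ccccc2)c2c(=O)cc(-c3ccc4OC(c5ccccc5)(c5ccccc5)Oc4c3)oc12 | intermediate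
20 | sodium salt of the 7''-O-sulfate of 19 | [Na+].O=C1c2c(OCc3ccc(OCc4ccccc4)cc3)cc(OCc3ccc(OCc4ccccc4)cc3)cc2O[C@@H](c2ccc(OCc3ccccc3)cc2)[C@@H]1c1c(OS(=O)(=O)[O-])cc(OCc2ccccc2)c2c(=O)cc(-c3ccc4OC(c5ccccc5)(c5ccccc5)Oc4c3)oc12 | intermediate
21 | sodium salt of the fully deprotected 7''-O-sulfate (not isolated) | [Na+].O=C1c2c(O)cc(O)cc2O[C@@H](c2ccc(O)cc2)[C@@H]1c1c(OS(=O)(=O)[O-])cc(O)c2c(=O)cc(-c3ccc(O)c(O)c3)oc12 | intermediate
22 | CNP0314990.1, (2R,3S)-naringenin-(3→8'')-luteolin 7''-O-(hydrogen sulfate) | O=C1c2c(O)cc(O)cc2O[C@@H](c2ccc(O)cc2)[C@@H]1c1c(OS(=O)(=O)O)cc(O)c2c(=O)cc(-c3ccc(O)c(O)c3)oc12 | target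

**Step count and risks**

Total steps: 14. Longest linear sequence: 12 (luteolin 1 to 22 through steps 1–5 and 8–14); steps 6–7 make the ring A bromide 11.

Steps most likely to fail:

Step 11. The ortho ether oxygen may attack the carbenoid to give a five-membered oxonium ylide that collapses by 1,2-benzyl shift. The carbenoid may also undergo Wolff rearrangement, or the catalyst may discriminate poorly between the enantiotopic benzylic hydrogens. The fallback sets out from ketone 15 and comes back at 18. MgBr2·OEt2 in toluene/Et2O, chelated to the ketone, should remove one of the two ortho BOB ethers (the 4-alkoxybenzyl group being far more labile than a plain benzyl ether) and give the 2-hydroxydeoxybenzoin F1. Condensation of the 2-hydroxydeoxybenzoin F1 with 4-(benzyloxy)benzaldehyde (piperidine, toluene, 80 °C; Knoevenagel condensation followed by oxa-Michael closure, the classical 3-arylflavanone synthesis) forms the same C2–C3 bond and ring C. It should give the trans flavanone as a racemate, that is 18 together with its (2S,3R) enantiomer F2. Preparative HPLC on a chiral stationary phase removes the (2S,3R) enantiomer F2 and returns 18.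

Step 8. The aryl-metal may act as a base and enolise the arylacetaldehyde instead of adding to it, or the silyl group may migrate from O7'' to the newly formed alkoxide. The fallback sets out from aldehyde 7 and comes back at ketone 15, bypassing 14. Pinnick oxidation (NaClO2, NaH2PO4, 2-methyl-2-butene, t-BuOH/H2O) gives the flavone-8-acetic acid F3. EtSH, EDC·HCl and DMAP convert it into the S-ethyl thioester F4. Aryllithium 12, made as in step 8, is transmetalated with ZnCl2 to the arylzinc chloride F5. Fukuyama coupling of the thioester F4 with the arylzinc chloride F5 (PdCl2(PPh3)2 cat., THF/toluene, rt) should give 15 directly. No alkoxide is formed, and the organozinc reagent is too weakly basic to enolise the acyl partner or to touch the flavone.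

Step 14. The hydrogenolysis may stall on the salt before all eight benzylic C–O bonds are broken, ring C may be opened reductively at the benzylic C2–O1 bond on prolonged exposure, or the sulfate may be lost by solvolysis during the final protonation. The fallback sets out from phenol 19 and comes back at 22. The sulfate is introduced in masked, neutral form with 2,2,2-trichloroethyl chlorosulfate (Et3N, DMAP, THF), giving the 2,2,2-trichloroethyl aryl sulfate diester F6, which can be purified on silica. Transfer hydrogenolysis (Pd/C, HCO2NH4, MeOH/THF, rt) then removes the trichloroethyl group and all benzyl-type groups in a buffered medium and gives the ammonium salt F7. One equivalent of cold aqueous HCl converts the ammonium salt F7 into 22.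

Further compounds
F1 | step 11 | 2-hydroxydeoxybenzoin: 15 lacking one ortho 4-(benzyloxy)benzyl group | O=C(Cc1c(O[Si](C(C)C)(C(C)C)C(C)C)cc(OCc2ccccc2)c2c(=O)cc(-c3ccc4OC(c5ccccc5)(c5ccccc5)Oc4c3)oc12)c1c(O)cc(OCc2ccc(OCc3ccccc3)cc2)cc1OCc1ccc(OCc2ccccc2)cc1
F2 | step 11 | (2S,3R) enantiomer of 18, formed with 18 as the racemate | O=C1c2c(OCc3ccc(OCc4ccccc4)cc3)cc(OCc3ccc(OCc4ccccc4)cc3)cc2O[C@H](c2ccc(OCc3ccccc3)cc2)[C@H]1c1c(O[Si](C(C)C)(C(C)C)C(C)C)cc(OCc2ccccc2)c2c(=O)cc(-c3ccc4OC(c5ccccc5)(c5ccccc5)Oc4c3)oc12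
F3 | step 8 | [5-benzyloxy-2-(2,2-diphenyl-1,3-benzodioxol-5-yl)-4-oxo-7-(triisopropylsilyloxy)chromen-8-yl]acetic acid | OC(=O)Cc1c(O[Si](C(C)C)(C(C)C)C(C)C)cc(OCc2ccccc2)c2c(=O)cc(-c3ccc4OC(c5ccccc5)(c5ccccc5)Oc4c3)oc12
F4 | step 8 | S-ethyl thioester of F3 | CCSC(=O)Cc1c(O[Si](C(C)C)(C(C)C)C(C)C)cc(OCc2ccccc2)c2c(=O)cc(-c3ccc4OC(c5ccccc5)(c5ccccc5)Oc4c3)oc12
F5 | step 8 | chloro{2,4,6-tris[4-(benzyloxy)benzyloxy]phenyl}zinc | Cl[Zn]c1c(OCc2ccc(OCc3ccccc3)cc2)cc(OCc2ccc(OCc3ccccc3)cc2)cc1OCc1ccc(OCc2ccccc2)cc1
F6 | step 14 | 2,2,2-trichloroethyl sulfate diester of phenol 19 | O=C1c2c(OCc3ccc(OCc4ccccc4)cc3)cc(OCc3ccc(OCc4ccccc4)cc3)cc2O[C@@H](c2ccc(OCc3ccccc3)cc2)[C@@H]1c1c(OS(=O)(=O)OCC(Cl)(Cl)Cl)cc(OCc2ccccc2)c2c(=O)cc(-c3ccc4OC(c5ccccc5)(c5ccccc5)Oc4c3)oc12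
F7 | step 14 | ammonium salt of the fully deprotected 7''-O-sulfate | [NH4+].O=C1c2c(O)cc(O)cc2O[C@@H](c2ccc(O)cc2)[C@@H]1c1c(OS(=O)(=O)[O-])cc(O)c2c(=O)cc(-c3ccc(O)c(O)c3)oc12
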